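**Assumptions (one line each)**
- Daucane numbering is used in the explanations: C1 = quaternary C–Me, C4 = C(OH)(iPr), C5 = ring-fusion CH, C6 = CH–O, C8/C9 = epoxide carbons. Read from the target SMILES: trans ring fusion (1β-Me, 5α-H), 4β-OH, 6α-ester, 8α,9α-epoxide.
- (S)-(+)-Terpinen-4-ol is taken as enantiopure (≥98% ee); commercial lots are often scalemic and would need upgrading by preparative chiral chromatography first.

## Retrosynthetic overview
1. Target ⇐ global desilylation ⇐ C6 acylation ⇐ C6-OH-directed 8α,9α-epoxidation of the 4-O-TES-protected diol 13.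
2. That diol ⇐ CO2Me→CH3 and α-face hydroboration of the C5=C6 bond of a bicyclo[5.3.0]deca-1,4-diene ester.
3. Key step: the seven-membered ring and the C1 quaternary centre are formed together by a Rh(II)-vinylcarbenoid [4+3] (cyclopropanation / divinylcyclopropane Cope) between a 1-vinylcyclopentene and methyl 2-diazobut-3-enoate.
4. The vinylcyclopentene, carrying the C4 carbinol stereocentre, comes from (S)-terpinen-4-ol by ozonolysis, aldol ring contraction and Wittig methylenation.
5. Ring order: five-membered ring first (terpene ring contraction), then the seven-membered ring ([4+3]).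

## Forward route

**Step 1**
Reactants: 1, (S)-(+)-terpinen-4-ol
Product: 2, (S)-triethyl{[4-methyl-1-(propan-2-yl)cyclohex-3-en-1-yl]oxy}silane
Conditions: TESOTf, 2,6-lutidine, CH2Cl2, 0 °C
Reagents that add atoms: triethylsilyl triflate, CC[Si](CC)(CC)OS(=O)(=O)C(F)(F)F
Why: Silyl triflate silylation of the tertiary alcohol blocks hemiketal/retro-aldol chemistry and Rh-carbenoid O–H insertion later, and puts a bulky group on the β-face; the stereocentre is untouched.

**Step 2**
Reactants: 2
Product: 3, (S)-6-oxo-3-(propan-2-yl)-3-[(triethylsilyl)oxy]heptanal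
Conditions: O3, CH2Cl2/MeOH, −78 °C; then Me2S
Reagents that add atoms: ozone, [O-][O+]=O
Why: Ozonolysis with reductive work-up cleaves the only alkene to a methyl ketone and an aldehyde, leaving the quaternary carbinol centre intact.

**Step 3**
Reactants: 3
Product: 4, (R)-2-methyl-5-(propan-2-yl)-5-[(triethylsilyl)oxy]cyclopent-1-ene-1-carbaldehyde
Conditions: piperidine, AcOH (cat.), PhH, 60 °C
Reagents that add atoms: none
Why: Enamine-mediated intramolecular aldol condensation (aldehyde α-carbon onto the methyl ketone, 5-exo, as in the limonene keto-aldehyde ring contraction) gives the cyclopentene carbaldehyde; the descriptor changes S→R only through CIP priorities.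

**Step 4**
Reactants: 4
Product: 5, (R)-triethyl{[3-methyl-1-(propan-2-yl)-2-vinylcyclopent-2-en-1-yl]oxy}silane
Conditions: Ph3PCH3Br, KOtBu, THF, 0 °C → rt
Reagents that add atoms: methyltriphenylphosphonium bromide, C[P+](c1ccccc1)(c1ccccc1)c1ccccc1.[Br-]
Why: Wittig methylenation of the enal supplies C7 and gives the 1-vinylcyclopentene diene for the [4+3].

**Step 5**
Reactants: 6, methyl acetoacetate
Product: 7, methyl 2-diazo-3-oxobutanoate
Conditions: p-ABSA, Et3N, MeCN, 0 °C → rt
Reagents that add atoms: 4-acetamidobenzenesulfonyl azide, CC(=O)Nc1ccc(cc1)S(=O)(=O)N=[N+]=[N-]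
Why: Regitz diazo transfer to the active methylene.

**Step 6**
Reactants: 7
Product: 8, methyl 2-diazo-3-hydroxybutanoate
Conditions: NaBH4, MeOH, 0 °C
Reagents that add atoms: none
Why: Borohydride reduces the ketone chemoselectively; the diazo ester survives.

**Step 7**
Reactants: 8
Product: 9, methyl 2-diazobut-3-enoate (used at once as a cold solution)
Conditions: POCl3, Et3N, CH2Cl2, 0 °C
Reagents that add atoms: none
Why: Dehydration of the β-hydroxy diazo ester gives the parent vinyldiazoacetate, which must be used immediately because it electrocyclises to a pyrazole on standing.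

**Step 8 (key step)**
Reactants: 5 and 9
Product: 10, methyl (3R,8aR)-8a-methyl-3-(propan-2-yl)-3-[(triethylsilyl)oxy]-1,2,3,5,8,8a-hexahydroazulene-6-carboxylate
Conditions: Rh2(S-DOSP)4 (1 mol %), hexanes, −40 °C → rt, slow addition of 9 (2–3 equiv); then PhMe, 110 °C
Reagents that add atoms: none (all new atoms come from 9)
Why: Davies Rh(II)-vinylcarbenoid [4+3] (tandem cyclopropanation / divinylcyclopropane Cope): catalyst-controlled cyclopropanation of the terminal vinyl group gives the (1S,2S)-cis-divinylcyclopropane, and the boat Cope transfers that chirality to C1, with C10 bonding anti to OSiEt3 (the iPr face); heating is needed because the ring methyl is the inside (Z) substituent. The S-catalyst is my assignment by analogy with the reported styrene sense for Rh2(S-DOSP)4 and should be confirmed by running both enantiomers.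

**Step 9**
Reactants: 10
Product: 11, methyl (3R,3aS,4S,8aR)-4-hydroxy-8a-methyl-3-(propan-2-yl)-3-[(triethylsilyl)oxy]-1,2,3,3a,4,5,8,8a-octahydroazulene-6-carboxylate
Conditions: BH3·SMe2, THF, 0 °C → rt; then H2O2, aq. NaOAc, 0 °C
Reagents that add atoms: hydrogen peroxide, OO
Why: Hydroboration–oxidation is chemoselective for the electron-rich C5=C6 bond over the enoate and places boron on C6; syn addition on the α-face (anti to the allylic OSiEt3 and the angular methyl) would set 5α-H and 6α-OH, i.e. the trans ring fusion, in one step — but this facial preference is an expectation, not a certainty (see risks).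

**Step 10**
Reactants: 11
Product: 12, (3R,3aS,4S,8aR)-6-(hydroxymethyl)-8a-methyl-3-(propan-2-yl)-3-[(triethylsilyl)oxy]-1,2,3,3a,4,5,8,8a-octahydroazulen-4-ol
Conditions: DIBAL-H (3.5 equiv), CH2Cl2, −78 → 0 °C
Reagents that add atoms: none
Why: 1,2-Reduction of the enoate to the primary allylic alcohol; no stereocentre is affected.

**Step 11**
Reactants: 12
Product: 13, (3R,3aS,4S,8aR)-6,8a-dimethyl-3-(propan-2-yl)-3-[(triethylsilyl)oxy]-1,2,3,3a,4,5,8,8a-octahydroazulen-4-ol
Conditions: SO3·pyridine, THF, 0 °C; then LiAlH4, 0 °C → rt (one pot)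
Reagents that add atoms: none
Why: Corey allylic deoxygenation: the unhindered primary allylic alcohol is sulfated selectively and the sulfate is displaced by hydride without alkene migration, giving the C8 methyl; the hindered C6-OH is retained.

**Step 12**
Reactants: 13
Product: 14, (3R,3aS,4S,6R,7S,8aR)-6,7-epoxy-6,8a-dimethyl-3-(propan-2-yl)-3-[(triethylsilyl)oxy]decahydroazulen-4-ol (8α,9α-epoxide)
Conditions: VO(acac)2 (5 mol %), t-BuOOH, CH2Cl2, 0 °C → rt
Reagents that add atoms: tert-butyl hydroperoxide, CC(C)(C)OO
Why: Vanadium-catalysed hydroxyl-directed epoxidation: the homoallylic 6α-OH delivers oxygen to the same (α) face of C8=C9, which is also the face away from the angular methyl.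

**Step 13**
Reactants: 15, 4-hydroxybenzoic acid
Product: 16, 4-[(tert-butyldimethylsilyl)oxy]benzoic acid
Conditions: TBSCl (2.2 equiv), imidazole, DMF; then K2CO3, THF/MeOH/H2O
Reagents that add atoms: tert-butyldimethylsilyl chloride, CC(C)(C)[Si](C)(C)Cl
Why: Bis-silylation followed by selective hydrolysis of the labile silyl ester masks the phenol so the acid cannot self-condense.

**Step 14**
Reactants: 14 and 16
Product: 17, the 4-[(tert-butyldimethylsilyl)oxy]benzoate of 14 at C6-OH
Conditions: DCC, DMAP, CH2Cl2, rt
Reagents that add atoms: none (all new atoms come from 16)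
Why: Steglich esterification of the only free (secondary) hydroxyl with retention at C6; the tertiary oxygen is silylated and the epoxide tolerates the neutral conditions.

**Step 15**
Reactants: 17
Product: 18, target
Conditions: TBAF, AcOH (buffer), THF, 0 °C → rt
Reagents that add atoms: none
Why: Fluoride removes both the aryl TBS ether and the tertiary TES ether; the buffered conditions spare the benzoate and the trisubstituted epoxide.

## Compound list
1 | (S)-(+)-terpinen-4-ol | CC(C)[C@]1(O)CCC(C)=CC1 | starting material
2 | (S)-terpinen-4-ol TES ether | CC(C)[C@]1(O[Si](CC)(CC)CC)CCC(C)=CC1 | intermediate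
3 | (S)-6-oxo-3-(propan-2-yl)-3-[(triethylsilyl)oxy]heptanal | CC(C)[C@@](O[Si](CC)(CC)CC)(CC=O)CCC(C)=O | intermediate
4 | (R)-2-methyl-5-(propan-2-yl)-5-[(triethylsilyl)oxy]cyclopent-1-ene-1-carbaldehyde | CC(C)[C@]1(O[Si](CC)(CC)CC)CCC(C)=C1C=O | intermediate
5 | (R)-triethyl{[3-methyl-1-(propan-2-yl)-2-vinylcyclopent-2-en-1-yl]oxy}silane | CC(C)[C@]1(O[Si](CC)(CC)CC)CCC(C)=C1C=C | intermediate
6 | methyl acetoacetate | CC(=O)CC(=O)OC | starting material
7 | methyl 2-diazo-3-oxobutanoate | CC(=O)C(=[N+]=[N-])C(=O)OC | intermediate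
8 | methyl 2-diazo-3-hydroxybutanoate | CC(O)C(=[N+]=[N-])C(=O)OC | intermediate
9 | methyl 2-diazobut-3-enoate | C=CC(=[N+]=[N-])C(=O)OC | intermediate
10 | methyl (3R,8aR)-8a-methyl-3-(propan-2-yl)-3-[(triethylsilyl)oxy]-1,2,3,5,8,8a-hexahydroazulene-6-carboxylate | CC(C)[C@]1(O[Si](CC)(CC)CC)CC[C@]2(C)CC=C(C(=O)OC)CC=C21 | intermediate
11 | methyl (3R,3aS,4S,8aR)-4-hydroxy-8a-methyl-3-(propan-2-yl)-3-[(triethylsilyl)oxy]-1,2,3,3a,4,5,8,8a-octahydroazulene-6-carboxylate | CC(C)[C@]1(O[Si](CC)(CC)CC)CC[C@]2(C)CC=C(C(=O)OC)C[C@H](O)[C@H]21 | intermediate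
12 | (3R,3aS,4S,8aR)-6-(hydroxymethyl)-8a-methyl-3-(propan-2-yl)-3-[(triethylsilyl)oxy]-1,2,3,3a,4,5,8,8a-octahydroazulen-4-ol | CC(C)[C@]1(O[Si](CC)(CC)CC)CC[C@]2(C)CC=C(CO)C[C@H](O)[C@H]21 | intermediate
13 | (3R,3aS,4S,8aR)-6,8a-dimethyl-3-(propan-2-yl)-3-[(triethylsilyl)oxy]-1,2,3,3a,4,5,8,8a-octahydroazulen-4-ol | CC(C)[C@]1(O[Si](CC)(CC)CC)CC[C@]2(C)CC=C(C)C[C@H](O)[C@H]21 | intermediate
14 | (3R,3aS,4S,6R,7S,8aR)-6,7-epoxy-6,8a-dimethyl-3-(propan-2-yl)-3-[(triethylsilyl)oxy]decahydroazulen-4-ol | CC(C)[C@]1(O[Si](CC)(CC)CC)CC[C@]2(C)C[C@@H]3O[C@]3(C)C[C@H](O)[C@H]21 | intermediate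
15 | 4-hydroxybenzoic acid | OC(=O)c1ccc(O)cc1 | starting material
16 | 4-[(tert-butyldimethylsilyl)oxy]benzoic acid | CC(C)(C)[Si](C)(C)Oc1ccc(cc1)C(=O)O | intermediate
17 | bis-silyl derivative of the target (4-O-TES, aryl O-TBS) | CC(C)[C@]1(O[Si](CC)(CC)CC)CC[C@]2(C)C[C@@H]3O[C@]3(C)C[C@H](OC(=O)c3ccc(O[Si](C)(C)C(C)(C)C)cc3)[C@H]21 | intermediate
18 | target | CC(C)[C@]1(O)CC[C@]2(C)C[C@@H]3O[C@]3(C)C[C@H](OC(=O)c3ccc(O)cc3)[C@H]21 | target

## Summary
Total steps: 15 (11 in the main line, 3 for the diazo ester, 1 for the acid).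
Longest linear sequence: 11 steps from (S)-terpinen-4-ol (steps 1, 2, 3, 4, 8, 9, 10, 11, 12, 14, 15).

**Three steps most likely to fail, with fallbacks**

1. **Step 9, hydroboration face.** The α-face also carries the C4 isopropyl group and the fold of the seven-membered ring, so β-attack (giving the cis-fused 6β-ol) is a real possibility; the enoate could also compete slowly. Fallback: bring C6 in as a ketone instead. Convert 4 to the methyl ketone and its 2-silyloxydiene, run the [4+3] (with whichever Rh2(DOSP)4 antipode furnishes the required C1 configuration) so C6 arrives as an enol ether, convert the ester to methyl, then unmask the β-hydroxy ketone. C5 is then set thermodynamically (C6 acyl trans to iPr, i.e. trans-fused) and C6 by Me4NBH(OAc)3 reduction directed by the 4β-OH.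

2. **Step 8, [4+3].** The Cope must form a quaternary centre on a tetrasubstituted cyclopentene with the methyl pointing inside and the new bond on the iPr face; the substrate/catalyst pairing may also be mismatched, and 9 is unstable. Fallback: abandon the cycloaddition. Add an allyl unit 1,4 to enal 4 (allyl cuprate/TMSCl), methallylate the C6 aldehyde, and close C8=C9 by ring-closing metathesis.

3. **Step 3, aldol condensation.** The aldehyde enamine carries a β-silyloxy leaving group (E1cB loss would destroy the stereocentre), and the ketone-enolate mode would give the regioisomeric acetylcyclopentene. Fallback: change the order of stereocentre introduction. Vinylate commercial 2-bromo-3-methylcyclopent-2-enone (Stille), run the Rh [4+3] on this achiral dienone, using Rh2(DOSP)4 of the handedness appropriate to the target, so C1 is set by the catalyst alone, and install C4 last by iPrMgCl/CeCl3 addition to the ketone anti to the C5 substituent.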